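(The numbers in the tables are calculated on assumed constants; the scatter is artificial.)

Late in a run, look first at the X still unreacted: on the suspect list a chain begins by taking one X and each added unit takes another, so D and the chain count both grow out of that leftover.

| flask | X | G | remark | time |
|---|---|---|---|---|
| dusk | 0.055 M | 9.2 mol% | run made earlier |  |
| summer | 0.22 M | 9.2 mol% | run made earlier |  |
| south-east | 0.11 M | 9.2 mol% |  | 40 min |
| east | 0.11 M | 9.2 mol% |  | 120 min |

- dusk (time / min: D / %): 5.00: 2.1; 10.0: 9.7; 15.0: 22.6; 20.0: 41.0; 25.0: 55.7; 30.0: 68.9
- summer (time / min: D / %): 2.50: 3.1; 4.00: 11.4; 6.00: 28.0; 10.0: 66.3; 15.0: 90.5; 20.0: 99.2; 30.0: 100.2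

(readings scatter by 0.5 percentage points)

- the average divides the monomer in chains by the number of chains begun, living and dead together
- on the list of suspects stand: X + E -> J + D; X + J -> D + J; G -> E; E -> Z
- the earlier runs do not show the number of chains; that part of a forecast is a guess

- which of the two ends with the longer chains by the average number of monomer units in a chain (chains begun, living or dead) ("neither" if they lie within 10%) (south-east / east / neither)
- average number of monomer units in a chain (chains begun, living or dead) at the end, south-east
- average number of monomer units in a chain (chains begun, living or dead) at the end, east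

You take over south-east and east, one charge read at 40 min and at 120 min. Reckon the mean clearing constant, the logarithm of charged over remaining [X] divided by the time, which replaces the pseudo-first-order constant of X by its mean. At 20.0 min the logarithm reads 0.528 in dusk and 4.83 in summer. Since 0.11 M is the geometric mean of their charges, take the geometric mean: 0.0798 min⁻¹. Read it as rough: the 0.800% of X that summer's reading leaves carries a scatter of 0.5 percentage points.

Now check the error. The dusk readings give 0.0264 min⁻¹ on average up to 20.0 min, but 0.0640 min⁻¹ afterwards, so I reckon that carrying a mean read at 20.0 min on to later times overstates what remains. Expect roughly 4.11% of X at 40 min, probably less. As J accumulates, I reckon a growing share of X feeds propagation, so I estimate that between the readings the length rises by about 4.29% if few chains begin after the first reading, below the margin of 10%. Do not wait for longer chains. I commit to no absolute length, since the runs show no chain count.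

The forecast commits: neither, 120 and 125, noting “The absolute length depends on the unseen split between kp and kG.”

The simulation gives neither, with 70.3 for south-east and 70.7 for east, so the forecast's 120 stood 1.71 times too high. South-east holds 0.77% of its X at 40.0 min, less than the reckoned 4.11%, and its own mean constant over that time is 0.122 min⁻¹, above 0.0798 min⁻¹.

    X + E → J + D (k = 0.00780 L mol⁻¹ s⁻¹)
    X + J → D + J, rate k2*[J]*[X] (k = 1.80 L mol⁻¹ s⁻¹)
    G → E (k = 9.40 × 10⁻⁴ s⁻¹)
    E → Z (k = 9.80 × 10⁻⁴ s⁻¹)

For east left until 3.0 h, 0.0798 min⁻¹ leaves about 0.00694% of X at 120 min, so I expect its length to stay close to that of east. The computed length of that flask is 70.7.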